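0.0191 M of D is what the green run has consumed by 4.00 min, out of a charge of 0.082 M of X.

| setting | green | blue | flask |
|---|---|---|---|
| D | 0.027 M | 0.061 M | 0.041 M |
| X | 0.082 M (in portions, 2) | 0.082 M (in portions, 2) | 0.0820 M (in portions, 2) |
| remark | run made earlier; portions every 6.0 s | run made earlier; portions every 6.0 s | the portions of X follow each other after 6.0 s, the first at the start |
| time |  |  | 4.0 min |

| run | time / min | D / % | Z / % |
|---|---|---|---|
| green | 0.333 | 54.1 | 45.6 |
| green | 0.667 | 39.1 | 60.5 |
| green | 1.50 | 30.8 | 69.5 |
| green | 4.00 | 29.1 | 71.7 |
| blue | 0.500 | 44.4 | 56.0 |
| blue | 1.33 | 36.1 | 63.3 |
| blue | 2.50 | 34.6 | 64.4 |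
| blue | 4.00 | 35.0 | 64.6 |

(scatter of a reading: 0.5 percentage points)

- the analysis behind the earlier runs scatters by 0.5 percentage points, standard deviation
- a reading or a percentage of Z counts all its forms, free or not
- the reaction counts as stopped when no species that holds the D changes by six tenths of a point or more over the second half of the time

- the state of affairs at 4.0 min: stopped, and by what, or still going (all of D has reacted / forward and back rates have come level / X has run out first / it is still moving)
- share of the D used up at 4.0 min
- Z at 4.0 min, in percent of the D charged

I read the tables from their last rows. Green's D goes from 30.8% to 29.1% over its last interval, and blue's stays near 35.0%, so blue has gone flat and green has nearly done so, both with D unused. D and Z add up to 101% in green and 99.6% in blue, so what D loses stands as Z.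

Now I follow one molecule of X and suppose it has a second exit that uses no D. At each instant it takes D with chance [D]/([D]+β), where β is the concentration of D at which both exits are even: a selectivity factor in concentration units. Summed over the charge until X is gone, this gives

X charged = D used + β ln(D charged / D left).

The last rows give β as 0.0509 M in green and 0.0403 M in blue. Blue's is smaller, so β is no true constant, but I carry the mean as the even-chance concentration, 0.0456 M.

For the flask I solve the balance by repeated substitution. It gives 69.2% of D used, and I expect the stop to come from X being gone.

The forecast says 68.9% used, 68.8% Z, and forward and back rates have come level: “The flask should be level well before 4 min”. We differ slightly on the conversion and outright on the ending.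

The flask gives 68.9% used, 68.9% Z, and the ending: X has run out first.

    D + X + Z → 2 Z (k = 620 /M²/s)
    X → E (k = 0.0290 /s)
    G ⇌ Z, rate k3*(cs3 - [Z]) while solid is left; crystals form when [Z] > cs3 (solubility = 0.610 mM, k = 2.90 /s)
    D + X → Z (k = 0.130 /M/s)

In the flask, X passes into E and into Z together: half of the turnover to E is done by 0.339 min, and X is down to 1.10% of its charge at 2.00 min. From then on D stands at 31.1% while X, charged at twice the amount of D, falls to 0.016% of that charge, a smaller share than the part of D left. The flask's own result puts β at 0.0460 M. With the carried 0.0456 M, a neighbour flask charged with 0.049 M of X comes out at 47.3% used, and it stores 45.5%.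

(The readings were generated by integration on assumed constants; scatter was added.)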